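- Amounts first: coupling partner, at 0.200 M in theta and 0.400 M in gamma, exceeds the 0.050 M of each substrate, so you freeze it at its charge (pseudo-first-order) and count partner concentration times time. Call that the dose D 240 M·s: theta gets 240 M·s, gamma 240 M·s, the same at one temperature.

| flask | left-handed substrate | right-handed substrate | coupling partner | temperature | remark | time |
|---|---|---|---|---|---|---|
| Thursday's | 0.050 M | 0.050 M | 0.14 M | 20 °C | run made earlier |  |
| Monday's | 0.050 M | 0.050 M | 0.29 M | 31 °C | run made earlier |  |
| Sunday's | 0.050 M | 0.050 M | 0.32 M | 20 °C | run made earlier |  |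
| theta | 0.050 M | 0.050 M | 0.200 M | 25 °C |  | 20 min |
| gamma | 0.050 M | 0.050 M | 0.400 M | 25 °C |  | 10 min |

| run | time / min | left-handed product / % | left-handed substrate / % |
|---|---|---|---|
| Thursday's | 2.00 | 0.7 | 46.4 |
| Thursday's | 5.00 | 3.5 | 44.2 |
| Thursday's | 10.0 | 7.0 | 42.6 |
| Thursday's | 15.0 | 7.6 | 38.9 |
| Thursday's | 20.0 | 12.0 | 36.0 |
| Monday's | 1.50 | 3.4 | 42.8 |
| Monday's | 3.00 | 9.8 | 38.0 |
| Monday's | 6.00 | 18.7 | 31.6 |
| Monday's | 10.0 | 26.0 | 28.9 |
| Monday's | 20.0 | 42.6 | 18.2 |
| Sunday's | 4.00 | 5.8 | 40.7 |
| Sunday's | 8.00 | 9.6 | 36.9 |
| Sunday's | 12.0 | 15.8 | 34.9 |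
| Sunday's | 15.0 | 17.5 | 32.7 |
| Sunday's | 20.0 | 21.1 | 29.0 |

(readings scatter by 1 percentage point)

- coupling partner is single-handed; left-handed substrate and right-handed substrate are mirror images of each other, charged as a racemate, each of them at the stated concentration
- on the list of suspects stand: coupling partner + left-handed substrate -> left-handed product; left-handed substrate <-> achiral form; achiral form -> waste; coupling partner + right-handed substrate -> right-handed product; right-handed substrate <-> achiral form; coupling partner -> decomposition product
- the handed part of coupling partner does not stay in what it makes, so the products of the two hands are mirror images too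

1. which of the two ends with the higher amount of left-handed product, in percent of the left-handed substrate and right-handed substrate together charged ("neither" if they lie within 2 percentage points) (theta / gamma / neither)
2. left-handed product at the end, in percent of the left-handed substrate and right-handed substrate together charged, theta
3. left-handed product at the end, in percent of the left-handed substrate and right-handed substrate together charged, gamma

- Floor: Sunday's flask, colder at 20 °C, read 15.8 % of left-handed product at a dose of 230 M·s, smaller than D.
- Ceiling: Monday's flask, hotter at 31 °C, read 42.6 % at a dose of 348 M·s, larger than D.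
- Tighter: doubling Monday's time raised its product 1.64-fold, so Monday's curve bends, and scaling its 10.0 min reading straight up to D overshoots. That lowers the ceiling to 35.9 %.
- My number: 25 °C lies near the middle of the two temperatures, and rates climb roughly exponentially with temperature, so take the geometric mean of these readings, 23.8 %, for both flasks: neither wins, and no rate constant went into this reckoning.
- The forecast gives theta 23.5 % (20 % to 27 %) and gamma 21.5 % (18 % to 25 %), inside the bracket, with gamma 2 percentage points lower where I set them equal: “so they lie within 2 points: neither”.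
- The flasks give theta 22.3 % and gamma 22.7 %: neither.

    coupling partner + left-handed substrate → left-handed product (k = 0.160 M⁻¹ min⁻¹, Ea = 72.0 kJ mol⁻¹)
    left-handed substrate ⇌ achiral form (K = 0.0830, k = 0.0680 min⁻¹, Ea = 84.0 kJ mol⁻¹, ΔH = −25.0 kJ mol⁻¹)
    achiral form → waste (k = 0.0710 min⁻¹, Ea = 77.0 kJ mol⁻¹)
    coupling partner + right-handed substrate → right-handed product (k = 0.00520 M⁻¹ min⁻¹, Ea = 81.0 kJ mol⁻¹)
    right-handed substrate ⇌ achiral form (K = 0.0830, k = 0.0680 min⁻¹, Ea = 84.0 kJ mol⁻¹, ΔH = −25.0 kJ mol⁻¹)
    coupling partner → decomposition product (k = 1.80 × 10⁻⁵ min⁻¹, Ea = 112 kJ mol⁻¹)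
    (constants at 25 °C)

- In gamma at 10.0 min, right-handed substrate goes to achiral form, forward step alone, 35 times as fast as it couples. In gamma at 4.24 min, left-handed substrate couples at 0.91 of the rate of its forward step to achiral form.
- Gamma read at 4.0 min has a dose of 96.0 M·s, so scaling gamma's result down the line gives 9.08 %, a floor on a bending curve. That flask gives 10.8 %.

(Readings and results were computed with constants of no real substance.)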